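Keep the books on Q and follow one molecule of it through its forks.

| flask | Q | Z | remark | time |
|---|---|---|---|---|
| larch | 0.40 M | 0.40 M | run made earlier |  |
| alder | 0.40 M | 0.60 M | run made earlier |  |
| elm | 0.20 M | 0.80 M | run made earlier |  |
| flask | 0.40 M | 0.800 M |  | 15 d |

- larch (time / d: D / %, Q / %): 0.250: 0, 99.9; 0.625: 0, 99.5; 1.25: 12.1, 86.2; 2.50: 43.7, 20.3; 6.00: 10.0, 4.5; 12.0: 6.5, 1.8
- alder (time / d: D / %, Q / %): 0.250: 0, 99.6; 0.625: 2.5, 96.7; 1.25: 56.3, 31.2; 2.50: 38.7, 1.1; 6.00: 8.0, 0; 12.0: 5.8, 0.5
- elm (time / d: D / %, Q / %): 0.250: 0, 100.1; 0.625: 1.1, 99.8; 1.67: 57.5, 26.4; 5.00: 10.9, 0.1; 12.0: 5.9, 0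

(readings scatter by 0.3 percentage points)

1. the best time, 15 d at the latest, for D
2. the amount of D, in percent of the Q charged, at that time



First entry, the toll in Z. The larch run was charged with equal [Q] and [Z], and its Q still fell to 1.8% by 12.0 d. So each Q lost takes at most one Z, and with [Z] of 0.800 M against [Q] of 0.40 M, Q is the limiting reagent in the flask.

Second entry, the fork. A Q that has gone stands either as D or as something unread, so call D divided by the Q lost the kept share. At the highest D reading of the alder run, at 1.25 d, it reads 81.8%.

Third entry, the close. In the elm run at 12.0 d, Q reads 0% and D reads 5.9%, which gives a closing share, the kept share at the end of the books, of 5.90%.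

The alder run reads D 5.8% at 12.0 d, so expect the flask to close near 5.90% of the charge as well, and look for its best at the front. The flask has more Z than the alder run at the same [Q], so expect its best no later than 1.25 d; if the kept share holds and some Q still stands at that best, expect it below 81.8% of the charge.

The forecast gives 66% at 1 d: “The peak comes shortly after the front, when roughly 6% of Q remains”.

The flask gives 70.7% at 1.13 d, so the forecast stands within its margins.

    Q + Z + J → D + 2 J (k = 4.10 × 10⁻⁴ M⁻² s⁻¹)
    Q + Z → D + J (k = 2.60 × 10⁻⁸ M⁻¹ s⁻¹)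
    D ⇌ L (K = 17.0, k = 8.70 × 10⁻⁶ s⁻¹)

At 15.0 d the flask holds Q 0%, D 5.56% and L 94.4%, a kept share of 5.56% against the closing share of 5.90%. Now take the neighbouring flask with [Z] of 0.32 M, or 0.800 equiv, whose best is 37.6%. There Z is the limiting reagent, with 0% of it left at the end. One Z per Q lets 80.0% of the Q go, and the closing share of that is 4.72% as D. That neighbouring flask ends at 15.0 d with Q 20.0% and D 4.45%.

The runs stem from a simulated flask from invented constants.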